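Labels: C1 (CH bearing CH2O), C2, C3, C4 (alkene carbon bearing the trimethylcyclohexyl group Q), C5 (ring-fusion alkene carbon), C6, C7 (lactone α-CH), C8 (C=O), O9, C10 (OCH), C11 (ring-fusion CH). The route cuts C5–C11 and C3–C4: the cyclopentane C5–C6–C7–C10–C11 contains a three-atom tether C6–C7–C10 that the cis-oxetanone already clamps, and C4=C5 is a masked alkyne. A rhodium-catalysed intramolecular [4+2] cycloaddition of a cis-3-propargyl-4-dienyl β-lactone (no carbocycle except Q) therefore closes the cyclopentane together with the cyclohexene, delivers the hindered C4=C5 alkene and sets C11; hydrogenation of the remaining C1=C2 alkene then sets C1.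

Key step: step 11

Remark (assumption): the absolute sense of induction of O-trimethylsilylquinine (TMSQn, step 10) and of the NHC ligand (step 2) is taken from the usual models for these catalyst classes; if the opposite sense is found, O-trimethylsilylquinidine or the antipodal ligand is used.

Remark (nomenclature): in the tricyclic names the locants 1, 2, 5 and 11 are the labels C11, C10, C7 and C1; the Z descriptors of 12–14 and 16 denote the geometry in which the carbonyl-side carbon is trans to the vinyl group.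

Step 1
Reactants: 1 3-bromocyclohex-2-en-1-one; 2 tert-butyldimethyl(pent-4-yn-1-yloxy)silane
Product: 3 3-[5-(tert-butyldimethylsilyloxy)pent-1-yn-1-yl]cyclohex-2-en-1-one
Conditions: Pd(PPh3)2Cl2 (2 mol%), CuI (4 mol%), Et3N, THF, 23 °C
Reagents that add atoms: none
Why: Sonogashira coupling of a terminal alkyne with an activated β-bromo enone, for which oxidative addition is fast and the silyl ether is inert; no stereocentre is formed.

Step 2
Reactants: 3 3-[5-(tert-butyldimethylsilyloxy)pent-1-yn-1-yl]cyclohex-2-en-1-one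
Product: 4 (3S)-3-[5-(tert-butyldimethylsilyloxy)pent-1-yn-1-yl]-3-methylcyclohexan-1-one
Conditions: MeMgBr (1.3 equiv), Cu(OTf)2 (5 mol%), chiral imidazolinium chloride (NHC precursor, 6 mol%), Et2O, −10 °C; then aq NH4Cl
Reagents that add atoms: methylmagnesium bromide, C[Mg]Br
Why: Copper-catalysed asymmetric conjugate addition of a Grignard reagent to a 3-alkynylcyclohex-2-enone, a substrate class that reacts 1,4 under NHC–copper catalysis, so methyl adds to the β-carbon and the quaternary centre is set by the chiral ligand (the antipode giving the S ketone is used).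

Step 3
Reactants: 4 (3S)-3-[5-(tert-butyldimethylsilyloxy)pent-1-yn-1-yl]-3-methylcyclohexan-1-one
Product: 5 tert-butyldimethyl({5-[(1S)-1,3,3-trimethylcyclohexyl]pent-4-yn-1-yl}oxy)silane
Conditions: Me2Zn (2.5 equiv), TiCl4 (2.5 equiv), CH2Cl2, −40 °C to 0 °C
Reagents that add atoms: dimethyltitanium dichloride, C[Ti](C)(Cl)Cl (generated from dimethylzinc, C[Zn]C, and TiCl4, Cl[Ti](Cl)(Cl)Cl)
Why: Geminal dimethylation of a ketone with Me2TiCl2 (methyl addition, ionisation of the tertiary titanium alkoxide to a tertiary cation, capture by a second methyl), which leaves the non-adjacent quaternary centre and the alkyne untouched; any alcohol set free from the silyl ether converges in step 4.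

Step 4
Reactants: 5 tert-butyldimethyl({5-[(1S)-1,3,3-trimethylcyclohexyl]pent-4-yn-1-yl}oxy)silane
Product: 8 5-[(1S)-1,3,3-trimethylcyclohexyl]pent-4-ynoic acid, via alcohol 6 (not isolated), via aldehyde 7 (not isolated)
Conditions: CrO3, H2SO4, H2O/acetone, 0 °C to 23 °C
Reagents that add atoms: water, O (second carboxyl oxygen)
Why: Jones oxidation, in which the aqueous acid removes the primary silyl ether and chromic acid oxidises the alcohol through the aldehyde hydrate to the acid while the internal alkyne is inert.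

Step 5
Reactants: 8 5-[(1S)-1,3,3-trimethylcyclohexyl]pent-4-ynoic acid
Product: 9 5-[(1S)-1,3,3-trimethylcyclohexyl]pent-4-ynoyl chloride
Conditions: (COCl)2, DMF (cat.), CH2Cl2, 0 °C to 23 °C; used crude
Reagents that add atoms: oxalyl chloride, ClC(=O)C(=O)Cl
Why: DMF-catalysed conversion of a carboxylic acid into its chloride under neutral conditions gives the ketene precursor without touching the alkyne or the stereocentre.

Step 6
Reactants: 10 tert-butyldimethyl(prop-2-yn-1-yloxy)silane
Product: 11 methyl 4-(tert-butyldimethylsilyloxy)but-2-ynoate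
Conditions: n-BuLi, THF, −78 °C; then ClCO2Me, −78 °C to 0 °C
Reagents that add atoms: methyl chloroformate, COC(=O)Cl
Why: Deprotonation of the terminal alkyne and C-acylation of the lithium acetylide with a chloroformate is a standard ynoate synthesis.

Step 7
Reactants: 11 methyl 4-(tert-butyldimethylsilyloxy)but-2-ynoate
Product: 12 methyl (2Z)-3-[(tert-butyldimethylsilyloxy)methyl]penta-2,4-dienoate
Conditions: CH2=CHMgBr (1.5 equiv), CuBr·SMe2 (1.5 equiv), THF, −78 °C; then 11; MeOH then aq NH4Cl at −78 °C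
Reagents that add atoms: vinylmagnesium bromide, C=C[Mg]Br (transferred as ethenylcopper)
Why: syn-Carbocupration (conjugate addition) of the vinylcopper reagent to the ynoate at −78 °C and protonation of the configurationally stable alkenylcopper with retention place H and vinyl cis, so the ester is cis to CH2OTBS; the silyloxy group is too poor a leaving group for allene formation.

Step 8
Reactants: 12 methyl (2Z)-3-[(tert-butyldimethylsilyloxy)methyl]penta-2,4-dienoate
Product: 13 (2Z)-3-[(tert-butyldimethylsilyloxy)methyl]penta-2,4-dien-1-ol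
Conditions: DIBAL-H (2.5 equiv), CH2Cl2, −78 °C; Rochelle salt work-up
Reagents that add atoms: none
Why: DIBAL reduction of a conjugated ester to the allylic alcohol by 1,2-hydride delivery at low temperature leaves the diene geometry unchanged.

Step 9
Reactants: 13 (2Z)-3-[(tert-butyldimethylsilyloxy)methyl]penta-2,4-dien-1-ol
Product: 14 (2Z)-3-[(tert-butyldimethylsilyloxy)methyl]penta-2,4-dienal
Conditions: MnO2 (excess), CH2Cl2, 23 °C
Reagents that add atoms: none
Why: MnO2 oxidation is selective for allylic alcohols and neutral, and the geometry it must preserve (CHO trans to vinyl) is also the thermodynamically preferred one and cannot undergo oxa-6π ring closure.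

Step 10
Reactants: 9 5-[(1S)-1,3,3-trimethylcyclohexyl]pent-4-ynoyl chloride; 14 (2Z)-3-[(tert-butyldimethylsilyloxy)methyl]penta-2,4-dienal
Product: 16 (3R,4S)-4-{(1Z)-2-[(tert-butyldimethylsilyloxy)methyl]buta-1,3-dien-1-yl}-3-{3-[(1S)-1,3,3-trimethylcyclohexyl]prop-2-yn-1-yl}oxetan-2-one, via ketene 15 (not isolated)
Conditions: TMSQn (15 mol%), LiClO4 (1 equiv), iPr2NEt (2.5 equiv), CH2Cl2/Et2O, −78 °C, slow addition of 9; cold neutral work-up
Reagents that add atoms: none
Why: Alkaloid/lithium-salt catalysed acyl halide–aldehyde cyclocondensation (formal ketene–aldehyde [2+2] cycloaddition): the ketene is captured by TMSQn as a Z ammonium enolate, which adds to the lithium-activated aldehyde through a closed transition state and lactonises to the cis-3,4-disubstituted β-lactone, both new centres (C7 R, C10 S) being fixed by the alkaloid and the remote quaternary centre exerting no influence.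

Step 11
Reactants: 16 (3R,4S)-4-{(1Z)-2-[(tert-butyldimethylsilyloxy)methyl]buta-1,3-dien-1-yl}-3-{3-[(1S)-1,3,3-trimethylcyclohexyl]prop-2-yn-1-yl}oxetan-2-one
Product: 17 (1S,2S,5R)-11-[(tert-butyldimethylsilyloxy)methyl]-8-[(1S)-1,3,3-trimethylcyclohexyl]-3-oxatricyclo[5.4.0.0^2,5]undeca-7,10-dien-4-one
Conditions: [Rh(cod)(η6-C10H8)]SbF6 (5 mol%), CH2Cl2 (0.01 M), 23 °C, argon; product taken on at once
Reagents that add atoms: none
Why: Cationic monovalent rhodium binds the alkyne and the diene, oxidative cyclisation joins C5 to C11 (a rhodacyclopentene in which C4 is a vinyl ligand and C1–C2–C3 an η3-allyl) and reductive elimination joins C4 to the unsubstituted allyl terminus C3, so the sequence is a metal-catalysed intramolecular Diels–Alder ([4+2]) reaction of a 1,3-dien-8-yne. This is the closest known reaction type: rhodium-catalysed [4+2] cycloadditions of unactivated dienynes run at room temperature, whereas the thermal reaction would need temperatures at which a β-lactone loses CO2. The cyclopentane is closed by the C5–C11 bond in a 5-exo-dig sense across the tether C6–C7–C10 and the cyclohexa-1,4-diene by the C3–C4 reductive elimination, both within one catalytic cycle, so no ring remains to be closed afterwards. The only new stereocentre, C11, is controlled by the lactone: the cis-oxetanone holds both arms on one face, and allylic 1,3-strain with the CH2OTBS group that is cis to C10 on C1 puts H-10 in the diene plane, so the alkyne adds to the diene face anti to O9 and H-11 ends trans to H-10. Regiochemistry is dictated by the tether, and the alkyne delivers the tetrasubstituted C4=C5 alkene with Q already in place, the first bond being formed at the alkyne carbon remote from Q. The step needs cycloaddition to outrun ionisation of the dienylic C10–O9 bond, which a phosphine-free cationic catalyst at 23 °C and low loading should secure, and it needs the C11 face selectivity described above.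

Step 12
Reactants: 17 (1S,2S,5R)-11-[(tert-butyldimethylsilyloxy)methyl]-8-[(1S)-1,3,3-trimethylcyclohexyl]-3-oxatricyclo[5.4.0.0^2,5]undeca-7,10-dien-4-one
Product: 18 (1R,2S,5R,11S)-11-[(tert-butyldimethylsilyloxy)methyl]-8-[(1S)-1,3,3-trimethylcyclohexyl]-3-oxatricyclo[5.4.0.0^2,5]undec-7-en-4-one
Conditions: H2 (10 atm), RhCl(PPh3)3 (10 mol%), toluene, 25 °C
Reagents that add atoms: none
Why: Homogeneous hydrogenation with RhCl(PPh3)3 reduces the trisubstituted C1=C2 alkene but not the tetrasubstituted C4=C5 alkene shielded by the quaternary carbon and causes neither hydrogenolysis of the allylic C–O bond nor disproportionation of the 1,4-diene; H2 is delivered to the face opposite to the oxetanone and H-11, which sets C1 (S) with CH2OTBS trans to the C11–C10 bond.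

Step 13
Reactants: 18 (1R,2S,5R,11S)-11-[(tert-butyldimethylsilyloxy)methyl]-8-[(1S)-1,3,3-trimethylcyclohexyl]-3-oxatricyclo[5.4.0.0^2,5]undec-7-en-4-one
Product: 19 (1R,2S,5R,11S)-11-(hydroxymethyl)-8-[(1S)-1,3,3-trimethylcyclohexyl]-3-oxatricyclo[5.4.0.0^2,5]undec-7-en-4-one
Conditions: HF·pyridine, pyridine/THF, 0 °C
Reagents that add atoms: none
Why: Fluoride-mediated cleavage of the primary silyl ether under buffered acidic conditions that β-lactones tolerate affects no stereocentre.

Step 14
Reactants: 19 (1R,2S,5R,11S)-11-(hydroxymethyl)-8-[(1S)-1,3,3-trimethylcyclohexyl]-3-oxatricyclo[5.4.0.0^2,5]undec-7-en-4-one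
Product: 20 [(1R,2S,5R,11S)-4-oxo-8-[(1S)-1,3,3-trimethylcyclohexyl]-3-oxatricyclo[5.4.0.0^2,5]undec-7-en-11-yl]methyl butanoate
Conditions: butanoyl chloride, pyridine, CH2Cl2, 0 °C
Reagents that add atoms: butanoyl chloride, CCCC(=O)Cl
Why: O-Acylation of the primary alcohol with an acid chloride and pyridine at 0 °C is faster than any attack of the weak base on the β-lactone and completes the target.

Compound list
1 | 3-bromocyclohex-2-en-1-one | O=C1C=C(Br)CCC1 | starting material
2 | tert-butyldimethyl(pent-4-yn-1-yloxy)silane | C#CCCCO[Si](C)(C)C(C)(C)C | starting material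
3 | 3-[5-(tert-butyldimethylsilyloxy)pent-1-yn-1-yl]cyclohex-2-en-1-one | O=C1C=C(C#CCCCO[Si](C)(C)C(C)(C)C)CCC1 | intermediate
4 | (3S)-3-[5-(tert-butyldimethylsilyloxy)pent-1-yn-1-yl]-3-methylcyclohexan-1-one | CC(C)(C)[Si](C)(C)OCCCC#C[C@@]1(C)CCCC(=O)C1 | intermediate
5 | tert-butyldimethyl({5-[(1S)-1,3,3-trimethylcyclohexyl]pent-4-yn-1-yl}oxy)silane | CC(C)(C)[Si](C)(C)OCCCC#C[C@@]1(C)CCCC(C)(C)C1 | intermediate
6 | 5-[(1S)-1,3,3-trimethylcyclohexyl]pent-4-yn-1-ol | OCCCC#C[C@@]1(C)CCCC(C)(C)C1 | intermediate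
7 | 5-[(1S)-1,3,3-trimethylcyclohexyl]pent-4-ynal | O=CCCC#C[C@@]1(C)CCCC(C)(C)C1 | intermediate
8 | 5-[(1S)-1,3,3-trimethylcyclohexyl]pent-4-ynoic acid | OC(=O)CCC#C[C@@]1(C)CCCC(C)(C)C1 | intermediate
9 | 5-[(1S)-1,3,3-trimethylcyclohexyl]pent-4-ynoyl chloride | ClC(=O)CCC#C[C@@]1(C)CCCC(C)(C)C1 | intermediate
10 | tert-butyldimethyl(prop-2-yn-1-yloxy)silane | C#CCO[Si](C)(C)C(C)(C)C | starting material
11 | methyl 4-(tert-butyldimethylsilyloxy)but-2-ynoate | COC(=O)C#CCO[Si](C)(C)C(C)(C)C | intermediate
12 | methyl (2Z)-3-[(tert-butyldimethylsilyloxy)methyl]penta-2,4-dienoate | COC(=O)/C=C(/C=C)CO[Si](C)(C)C(C)(C)C | intermediate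
13 | (2Z)-3-[(tert-butyldimethylsilyloxy)methyl]penta-2,4-dien-1-ol | OC/C=C(/C=C)CO[Si](C)(C)C(C)(C)C | intermediate
14 | (2Z)-3-[(tert-butyldimethylsilyloxy)methyl]penta-2,4-dienal | O=C/C=C(/C=C)CO[Si](C)(C)C(C)(C)C | intermediate
15 | {3-[(1S)-1,3,3-trimethylcyclohexyl]prop-2-yn-1-yl}ketene | O=C=CCC#C[C@@]1(C)CCCC(C)(C)C1 | intermediate
16 | (3R,4S)-4-{(1Z)-2-[(tert-butyldimethylsilyloxy)methyl]buta-1,3-dien-1-yl}-3-{3-[(1S)-1,3,3-trimethylcyclohexyl]prop-2-yn-1-yl}oxetan-2-one | C(#C[C@@]1(C)CCCC(C)(C)C1)C[C@H]2C(=O)O[C@H]2/C=C(/C=C)CO[Si](C)(C)C(C)(C)C | intermediate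
17 | (1S,2S,5R)-11-[(tert-butyldimethylsilyloxy)methyl]-8-[(1S)-1,3,3-trimethylcyclohexyl]-3-oxatricyclo[5.4.0.0^2,5]undeca-7,10-dien-4-one | CC(C)(C)[Si](C)(C)OCC1=CCC([C@@]2(C)CCCC(C)(C)C2)=C2C[C@H]3C(=O)O[C@H]3[C@@H]21 | intermediate
18 | (1R,2S,5R,11S)-11-[(tert-butyldimethylsilyloxy)methyl]-8-[(1S)-1,3,3-trimethylcyclohexyl]-3-oxatricyclo[5.4.0.0^2,5]undec-7-en-4-one | CC(C)(C)[Si](C)(C)OC[C@H]1CCC([C@@]2(C)CCCC(C)(C)C2)=C2C[C@H]3C(=O)O[C@H]3[C@@H]21 | intermediate
19 | (1R,2S,5R,11S)-11-(hydroxymethyl)-8-[(1S)-1,3,3-trimethylcyclohexyl]-3-oxatricyclo[5.4.0.0^2,5]undec-7-en-4-one | OC[C@H]1CCC([C@@]2(C)CCCC(C)(C)C2)=C2C[C@H]3C(=O)O[C@H]3[C@@H]21 | intermediate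
20 | [(1R,2S,5R,11S)-4-oxo-8-[(1S)-1,3,3-trimethylcyclohexyl]-3-oxatricyclo[5.4.0.0^2,5]undec-7-en-11-yl]methyl butanoate | CCCC(=O)OC[C@H]1CCC([C@@]2(C)CCCC(C)(C)C2)=C2C[C@H]3C(=O)O[C@H]3[C@@H]21 | target

Total step count: 14. Longest linear sequence: 10 steps (steps 1–5 and 10–14); the dienal branch (steps 6–9) joins at step 10.

Steps most likely to fail

Step 11. The catalyst may ionise the dienylic C10–O9 bond of the strained lactone, or the alkyne carrying the quaternary carbon may fail to enter the metallacycle. The fallback takes the strained ring out of play for the cycloaddition and sets out from 16. LiOH (THF/H2O, 0 °C) opens the lactone to the syn β-hydroxy acid F4, and TESOTf/2,6-lutidine gives the triethylsilyl ether triethylsilyl ester F5. The intramolecular Diels–Alder reaction is then run on this open-chain dienyne, thermally (toluene, BHT, sealed tube, 170 °C) or with the same rhodium catalyst, to give the bicyclic cyclohexadiene F6. Aqueous AcOH/THF cleaves the silyl ester and the secondary TES ether (primary TBS ether retained) to the hydroxy acid F7, and TsCl/pyridine (0 °C) closes the oxetanone with retention, coming back to the route at 17. In this variant the four-membered ring is reclosed after the carbocycles, and C11 is controlled by allylic 1,3-strain with the C10 silyloxy centre alone.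

Step 10. The conjugated aldehyde may react sluggishly with the ammonium enolate, the ketene may dimerise instead, or the dienyl lactone may ring-open under the Lewis acid or on work-up. The fallback sets out from acid 8 and dienal 14. Acid 8 is converted (PivCl, Et3N; then the lithium salt of (R)-4-benzyloxazolidin-2-one) into the N-acyl oxazolidinone F1. Its dibutylboron Z enolate (Bu2BOTf, iPr2NEt, −78 °C) adds to 14 in an Evans syn-aldol reaction to give the (2R,3S) adduct F2. LiOH/H2O2 removes the auxiliary to give the syn β-hydroxy acid F3, and carboxyl activation (TsCl, pyridine, 0 °C) lactonises with retention at both centres, coming back to the route at 16.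

Step 12. Facial selectivity at C1 may be poor, or the 1,4-diene may isomerise or over-reduce before selective reduction. The fallback sets C1 under thermodynamic control and sets out from 17. HF·pyridine gives the dienyl alcohol F8, and MnO2 oxidises the allylic alcohol to the enal F9. Conjugate reduction with [(Ph3P)CuH]6 (toluene, 23 °C) gives the saturated aldehyde F10, whose C1 centre is epimerisable and should settle (silica gel or a trace of DBU) in the equatorial arrangement trans to C10. Zn(BH4)2 (Et2O, −20 °C) reduces the aldehyde without touching the lactone, coming back to the route at 19.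

Further compounds
F1 | step 10 | (4R)-4-benzyl-3-{5-[(1S)-1,3,3-trimethylcyclohexyl]pent-4-ynoyl}oxazolidin-2-one | O=C(CCC#C[C@@]1(C)CCCC(C)(C)C1)N2[C@H](Cc3ccccc3)COC2=O
F2 | step 10 | (4R)-4-benzyl-3-[(2R,3S,4Z)-5-[(tert-butyldimethylsilyloxy)methyl]-3-hydroxy-2-{3-[(1S)-1,3,3-trimethylcyclohexyl]prop-2-yn-1-yl}hepta-4,6-dienoyl]oxazolidin-2-one | C(#C[C@@]1(C)CCCC(C)(C)C1)C[C@H]([C@@H](O)/C=C(/C=C)CO[Si](C)(C)C(C)(C)C)C(=O)N2[C@H](Cc3ccccc3)COC2=O
F3 | step 10 | (2R,3S,4Z)-5-[(tert-butyldimethylsilyloxy)methyl]-3-hydroxy-2-{3-[(1S)-1,3,3-trimethylcyclohexyl]prop-2-yn-1-yl}hepta-4,6-dienoic acid | C(#C[C@@]1(C)CCCC(C)(C)C1)C[C@H]([C@@H](O)/C=C(/C=C)CO[Si](C)(C)C(C)(C)C)C(=O)O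
F4 | step 11 | (2R,3S,4Z)-5-[(tert-butyldimethylsilyloxy)methyl]-3-hydroxy-2-{3-[(1S)-1,3,3-trimethylcyclohexyl]prop-2-yn-1-yl}hepta-4,6-dienoic acid | C(#C[C@@]1(C)CCCC(C)(C)C1)C[C@H]([C@@H](O)/C=C(/C=C)CO[Si](C)(C)C(C)(C)C)C(=O)O
F5 | step 11 | triethylsilyl (2R,3S,4Z)-5-[(tert-butyldimethylsilyloxy)methyl]-3-(triethylsilyloxy)-2-{3-[(1S)-1,3,3-trimethylcyclohexyl]prop-2-yn-1-yl}hepta-4,6-dienoate | C(#C[C@@]1(C)CCCC(C)(C)C1)C[C@H]([C@@H](O[Si](CC)(CC)CC)/C=C(/C=C)CO[Si](C)(C)C(C)(C)C)C(=O)O[Si](CC)(CC)CC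
F6 | step 11 | triethylsilyl (1S,2R,7aS)-7-[(tert-butyldimethylsilyloxy)methyl]-1-(triethylsilyloxy)-4-[(1S)-1,3,3-trimethylcyclohexyl]-2,3,5,7a-tetrahydro-1H-indene-2-carboxylate | CC(C)(C)[Si](C)(C)OCC1=CCC([C@@]2(C)CCCC(C)(C)C2)=C2C[C@@H](C(=O)O[Si](CC)(CC)CC)[C@@H](O[Si](CC)(CC)CC)[C@@H]21
F7 | step 11 | (1S,2R,7aS)-7-[(tert-butyldimethylsilyloxy)methyl]-1-hydroxy-4-[(1S)-1,3,3-trimethylcyclohexyl]-2,3,5,7a-tetrahydro-1H-indene-2-carboxylic acid | CC(C)(C)[Si](C)(C)OCC1=CCC([C@@]2(C)CCCC(C)(C)C2)=C2C[C@@H](C(=O)O)[C@@H](O)[C@@H]21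
F8 | step 12 | (1S,2S,5R)-11-(hydroxymethyl)-8-[(1S)-1,3,3-trimethylcyclohexyl]-3-oxatricyclo[5.4.0.0^2,5]undeca-7,10-dien-4-one | OCC1=CCC([C@@]2(C)CCCC(C)(C)C2)=C2C[C@H]3C(=O)O[C@H]3[C@@H]21
F9 | step 12 | (1S,2S,5R)-4-oxo-8-[(1S)-1,3,3-trimethylcyclohexyl]-3-oxatricyclo[5.4.0.0^2,5]undeca-7,10-diene-11-carbaldehyde | O=CC1=CCC([C@@]2(C)CCCC(C)(C)C2)=C2C[C@H]3C(=O)O[C@H]3[C@@H]21
F10 | step 12 | (1R,2S,5R,11S)-4-oxo-8-[(1S)-1,3,3-trimethylcyclohexyl]-3-oxatricyclo[5.4.0.0^2,5]undec-7-ene-11-carbaldehyde | O=C[C@H]1CCC([C@@]2(C)CCCC(C)(C)C2)=C2C[C@H]3C(=O)O[C@H]3[C@@H]21
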